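**Retrosynthetic overview**

1. The (E)-propenal is added last by a Wittig two-carbon homologation of a C1 formyl group on ring A, after one acidic global deprotection.
2. Ring B (the 1,4-dioxane) is closed by joining the oxygen on C7' to C3 of ring A: copper-catalysed intramolecular O-arylation of a threo (7'S,8'S) arylglycerol 2,6-diiodophenyl ether, and in the same flask methoxide replaces the second iodine to give the C5 methoxy group.
3. Enabling feature: the C4 ether oxygen of ring A is flanked by two oxygen-bearing carbons, C3 and C5; written as C–I they are equivalent by rotation about the C4–O bond, each lies five atoms from the C7' hydroxyl, and the one not used for ring closure sits where the methoxy group belongs.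
4. The C7'–C8' bond and both stereocentres come from one Evans syn aldol between an (aryloxy)acetyl imide of (R)-4-benzyl-oxazolidinone and MOM-protected vanillin; the threo aldol maps onto the trans ring.
5. Ring order: ring A (4-hydroxy-3,5-diiodobenzaldehyde) and ring C (vanillin) are bought; ring B is the only ring formed, in step 8.

Key step: step 8

Remark: locants follow lignan usage (C7' benzylic carbon, C8' the carbon bearing the C9' hydroxymethyl; ring A = benzo ring with the side chain on C1 and oxygen on C3, C4 and C5; ring B = dioxane; ring C = guaiacyl ring), and the (aryloxy)acetyl imide 7 is assumed to follow the usual syn sense of glycolate-type boron aldol reactions.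

**Route**

Step 1
Reactants: 1 4-hydroxy-3,5-diiodobenzaldehyde
Product: 2 4-(1,3-dioxolan-2-yl)-2,6-diiodophenol
Conditions: ethylene glycol, p-TsOH (cat.), toluene, reflux, Dean–Stark
Reagents that add atoms: ethylene glycol (OCCO)
Why: acid-catalysed acetalisation with azeotropic removal of water masks the formyl group, which would otherwise compete as an aldol acceptor in step 5 and would activate ring A for aryl migration in step 8.

Step 2
Reactants: 3 (R)-4-benzyl-1,3-oxazolidin-2-one; 4 bromoacetyl bromide
Product: 6 (R)-4-benzyl-3-(bromoacetyl)-1,3-oxazolidin-2-one, via lithium oxazolidinide 5 (not isolated)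
Conditions: n-BuLi, THF, −78 °C; then 4, −78 °C to 0 °C
Reagents that add atoms: none
Why: N-acylation of the lithiated oxazolidinone at the acyl bromide, the more reactive of the two electrophilic carbons of 4 at low temperature, is the standard way to load an Evans auxiliary.

Step 3
Reactants: 2 4-(1,3-dioxolan-2-yl)-2,6-diiodophenol; 6 (R)-4-benzyl-3-(bromoacetyl)-1,3-oxazolidin-2-one
Product: 7 (R)-4-benzyl-3-{[4-(1,3-dioxolan-2-yl)-2,6-diiodophenoxy]acetyl}-1,3-oxazolidin-2-one
Conditions: K2CO3, DMF, 0 °C to rt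
Reagents that add atoms: none
Why: Williamson etherification by SN2 displacement of the activated α-bromo imide with the acidic, weakly basic 2,6-diiodophenoxide, which is too poor an acyl acceptor partner to cleave the imide.

Step 4
Reactants: 8 vanillin
Product: 9 3-methoxy-4-(methoxymethoxy)benzaldehyde
Conditions: MOMCl, i-Pr2NEt, CH2Cl2, 0 °C to rt
Reagents that add atoms: chloromethyl methyl ether (COCCl)
Why: O-alkylation of the phenol gives a MOM ether that is inert to the boron aldol, hydride and hot alkoxide and leaves in the final acid step.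

Step 5
Reactants: 7 (R)-4-benzyl-3-{[4-(1,3-dioxolan-2-yl)-2,6-diiodophenoxy]acetyl}-1,3-oxazolidin-2-one; 9 3-methoxy-4-(methoxymethoxy)benzaldehyde
Product: 12 (4R)-4-benzyl-3-{(2R,3S)-2-[4-(1,3-dioxolan-2-yl)-2,6-diiodophenoxy]-3-hydroxy-3-[3-methoxy-4-(methoxymethoxy)phenyl]propanoyl}-1,3-oxazolidin-2-one, via boron enolate 10 (not isolated), via boron aldolate 11 (not isolated)
Conditions: Bu2BOTf, i-Pr2NEt, CH2Cl2, −78 °C to 0 °C; then 9, −78 °C to 0 °C; then H2O2, pH 7 buffer, MeOH, 0 °C
Reagents that add atoms: none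
Why: Evans syn aldol, in which the (Z)-dibutylboron enolate adds to the aldehyde through a closed chair (Zimmerman–Traxler) transition state, so that the enolate geometry fixes the syn (threo) relationship and the (R)-benzyl auxiliary fixes the (2R,3S) sense, setting C8' and C7' together, while the amine-buffered boron reagent should leave the dioxolane and MOM groups alone.

Step 6
Reactants: 12 aldol adduct
Product: 13 (1S,2S)-2-[4-(1,3-dioxolan-2-yl)-2,6-diiodophenoxy]-1-[3-methoxy-4-(methoxymethoxy)phenyl]propane-1,3-diol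
Conditions: LiBH4, THF, MeOH (1 equiv), 0 °C
Reagents that add atoms: none
Why: reductive cleavage of the N-acyl oxazolidinone by hydride attack at the exocyclic carbonyl gives the 1,3-diol and returns the auxiliary without touching aryl iodides, acetals or either stereocentre (the descriptor at C8' changes from R to S only because the priorities change).

Step 7
Reactants: 13 diol
Product: 14 (1S,2S)-2-[4-(1,3-dioxolan-2-yl)-2,6-diiodophenoxy]-1-[3-methoxy-4-(methoxymethoxy)phenyl]-3-(trityloxy)propan-1-ol
Conditions: TrCl, Et3N, DMAP (cat.), CH2Cl2, rt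
Reagents that add atoms: trityl chloride (ClC(c1ccccc1)(c1ccccc1)c1ccccc1)
Why: tritylation is selective for the primary C9' hydroxyl on steric grounds, leaving the secondary C7' hydroxyl as the only nucleophile for ring closure, and a trityl ether neither migrates nor is cleaved under alkoxide conditions.

Step 8
Reactants: 14 trityl ether
Product: 16 (2S,3S)-6-(1,3-dioxolan-2-yl)-8-methoxy-3-[3-methoxy-4-(methoxymethoxy)phenyl]-2-[(trityloxy)methyl]-2,3-dihydro-1,4-benzodioxine, via iodobenzodioxane 15 (not isolated)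
Conditions: CuI (10 mol%), 1,10-phenanthroline (20 mol%), Cs2CO3, toluene, 90 °C; then NaOMe, MeOH, 110 °C (sealed), same flask
Reagents that add atoms: sodium methoxide ([Na+].[O-]C)
Why: Cs2CO3 generates the C7' alkoxide, which binds phenanthroline-ligated monovalent copper; the copper alkoxide activates one of the two equivalent C–I bonds ortho to the C4 ether oxygen of ring A and C–O reductive elimination joins the C7' oxygen to C3, after which methoxide added to the same flask is coupled by the same catalyst at the remaining C5–I bond. The closest known reaction types are the copper-catalysed intramolecular Ullmann O-arylation of 2-(2-halophenoxy)alkanols to 1,4-benzodioxanes and the copper-catalysed methoxylation of aryl iodides. Ring B is the only ring closed, a six-membered ring formed in a formally 6-exo mode at C3 through a seven-membered copper chelate. No new stereocentre is created, because only the O–H bond at C7' and aryl C–I bonds react, so the (7'S,8'S) threo configuration from the aldol step should be carried into the trans ring unchanged. The step needs site selectivity between the two iodines, six- over seven-membered closure and the right order of the two couplings: the first is removed by the local symmetry of the 2,6-diiodo-4-substituted phenyl ether, the second is secured by the trityl ether on the C9' oxygen, and the third by adding methoxide only after ring closure, when the single iodide left can only be methoxylated. The dioxolane keeps ring A unactivated so that the C7' alkoxide cannot start an oxygen-to-oxygen aryl migration (Smiles rearrangement), and the MOM ether on ring C blocks base-induced quinone methide opening at C7'.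

Step 9
Reactants: 16 protected benzodioxane
Product: 17 (2S,3S)-3-(4-hydroxy-3-methoxyphenyl)-2-(hydroxymethyl)-8-methoxy-2,3-dihydro-1,4-benzodioxine-6-carbaldehyde
Conditions: 3 M aq. HCl, THF, 45 °C
Reagents that add atoms: water (O)
Why: acid hydrolysis should remove the dioxolane (water supplies the formyl oxygen), the trityl ether and the MOM ether in one operation, and the trans ring is the thermodynamically preferred arrangement at C7' should the benzylic C–O bond ionise reversibly.

Step 10
Reactants: 17 aldehyde; 18 (triphenylphosphoranylidene)acetaldehyde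
Product: 19 (7'S,8'S)-nocomtal
Conditions: 18 (1.2 equiv), THF–toluene, 80 °C
Reagents that add atoms: none
Why: Wittig olefination with the stabilised formylmethylene ylide should give the (E)-enal and tolerates the free phenol and primary alcohol because the ylide is too weakly basic to deprotonate either.

**Compound list**

Benzodioxine names are numbered with O1 on the ring carbon next to C8, so C2 = C8' and C3 = C7'.

1 | 4-hydroxy-3,5-diiodobenzaldehyde | O=Cc1cc(I)c(O)c(I)c1 | starting material
2 | 4-(1,3-dioxolan-2-yl)-2,6-diiodophenol | Oc1c(I)cc(cc1I)C1OCCO1 | intermediate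
3 | (R)-4-benzyl-1,3-oxazolidin-2-one | O=C1N[C@H](Cc2ccccc2)CO1 | starting material
4 | bromoacetyl bromide | O=C(Br)CBr | starting material
5 | lithium (R)-4-benzyl-2-oxo-1,3-oxazolidin-3-ide | [Li]N1[C@H](Cc2ccccc2)COC1=O | intermediate
6 | (R)-4-benzyl-3-(bromoacetyl)-1,3-oxazolidin-2-one | BrCC(=O)N1[C@H](Cc2ccccc2)COC1=O | intermediate
7 | (R)-4-benzyl-3-{[4-(1,3-dioxolan-2-yl)-2,6-diiodophenoxy]acetyl}-1,3-oxazolidin-2-one | O=C(COc1c(I)cc(cc1I)C1OCCO1)N1[C@H](Cc2ccccc2)COC1=O | intermediate
8 | vanillin (4-hydroxy-3-methoxybenzaldehyde) | COc1cc(C=O)ccc1O | starting material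
9 | 3-methoxy-4-(methoxymethoxy)benzaldehyde | COCOc1ccc(C=O)cc1OC | intermediate
10 | (Z)-dibutylboron enolate of 7 (boryloxy and aryloxy groups cis) | CCCCB(CCCC)O/C(=C\Oc1c(I)cc(cc1I)C1OCCO1)N1[C@H](Cc2ccccc2)COC1=O | intermediate
11 | dibutylboron aldolate of 12 (O-dibutylboryl on the (3S) carbinol oxygen, (2R) at the aryloxy carbon) | COCOc1ccc(cc1OC)[C@H](OB(CCCC)CCCC)[C@@H](Oc1c(I)cc(cc1I)C1OCCO1)C(=O)N1[C@H](Cc2ccccc2)COC1=O | intermediate
12 | (4R)-4-benzyl-3-{(2R,3S)-2-[4-(1,3-dioxolan-2-yl)-2,6-diiodophenoxy]-3-hydroxy-3-[3-methoxy-4-(methoxymethoxy)phenyl]propanoyl}-1,3-oxazolidin-2-one | COCOc1ccc(cc1OC)[C@H](O)[C@@H](Oc1c(I)cc(cc1I)C1OCCO1)C(=O)N1[C@H](Cc2ccccc2)COC1=O | intermediate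
13 | (1S,2S)-2-[4-(1,3-dioxolan-2-yl)-2,6-diiodophenoxy]-1-[3-methoxy-4-(methoxymethoxy)phenyl]propane-1,3-diol | COCOc1ccc(cc1OC)[C@H](O)[C@@H](Oc1c(I)cc(cc1I)C1OCCO1)CO | intermediate
14 | (1S,2S)-2-[4-(1,3-dioxolan-2-yl)-2,6-diiodophenoxy]-1-[3-methoxy-4-(methoxymethoxy)phenyl]-3-(trityloxy)propan-1-ol | COCOc1ccc(cc1OC)[C@H](O)[C@@H](Oc1c(I)cc(cc1I)C1OCCO1)COC(c1ccccc1)(c1ccccc1)c1ccccc1 | intermediate
15 | (2S,3S)-6-(1,3-dioxolan-2-yl)-8-iodo-3-[3-methoxy-4-(methoxymethoxy)phenyl]-2-[(trityloxy)methyl]-2,3-dihydro-1,4-benzodioxine | COCOc1ccc(cc1OC)[C@@H]2Oc3cc(C5OCCO5)cc(I)c3O[C@H]2COC(c4ccccc4)(c4ccccc4)c4ccccc4 | intermediate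
16 | (2S,3S)-6-(1,3-dioxolan-2-yl)-8-methoxy-3-[3-methoxy-4-(methoxymethoxy)phenyl]-2-[(trityloxy)methyl]-2,3-dihydro-1,4-benzodioxine | COCOc1ccc(cc1OC)[C@@H]2Oc3cc(C5OCCO5)cc(OC)c3O[C@H]2COC(c4ccccc4)(c4ccccc4)c4ccccc4 | intermediate
17 | (2S,3S)-3-(4-hydroxy-3-methoxyphenyl)-2-(hydroxymethyl)-8-methoxy-2,3-dihydro-1,4-benzodioxine-6-carbaldehyde | COc1cc([C@@H]2Oc3cc(C=O)cc(OC)c3O[C@H]2CO)ccc1O | intermediate
18 | (triphenylphosphoranylidene)acetaldehyde | O=CC=P(c1ccccc1)(c1ccccc1)c1ccccc1 | starting material
19 | (7'S,8'S)-nocomtal, (E)-3-[(2S,3S)-3-(4-hydroxy-3-methoxyphenyl)-2-(hydroxymethyl)-8-methoxy-2,3-dihydro-1,4-benzodioxin-6-yl]prop-2-enal | COc1cc([C@@H]2Oc3cc(/C=C/C=O)cc(OC)c3O[C@H]2CO)ccc1O | target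

**Step count**

Total steps: 10. Longest linear sequence: 8 (steps 1, 3, 5, 6, 7, 8, 9, 10).

**Steps most likely to fail, with fallbacks**

Step 8. Ring closure at the hindered secondary C7' alkoxide may be too slow, so that methoxide later substitutes both iodides, or reductive loss of iodine may accompany the hot methoxide stage. The fallback sets out from 6 (with 9 and commercial 5-bromovanillin) and returns at 16; it carries the methoxy group in from the start and forms only one C–O bond, with palladium. 5-Bromovanillin is acetalised (ethylene glycol, p-TsOH, toluene, Dean–Stark) to 2-bromo-4-(1,3-dioxolan-2-yl)-6-methoxyphenol F1. Alkylation with 6 (K2CO3, DMF) gives the (aryloxy)acetyl imide F2. The same boron aldol with 9 (Bu2BOTf, i-Pr2NEt, CH2Cl2, −78 °C to 0 °C) gives the syn adduct F3. LiBH4 (THF, MeOH, 0 °C) gives the diol F4, and TrCl/Et3N gives the trityl ether F5. Palladium-catalysed intramolecular etherification of the aryl bromide (Pd(OAc)2, 2-(di-tert-butylphosphino)-1,1'-binaphthyl, Cs2CO3, toluene, 80 °C) should then give 16.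

Step 5. Enolisation may be slow or facial selectivity eroded by the bulky 2,6-diiodoaryloxy group, or the boron Lewis acid may open the dioxolane. The fallback sets out from 2 and 9 and returns at 13; it replaces auxiliary control by catalyst-controlled ketone reduction with dynamic kinetic resolution. Phenol 2 is alkylated with ethyl bromoacetate (K2CO3, DMF) to ethyl [4-(1,3-dioxolan-2-yl)-2,6-diiodophenoxy]acetate F6. Its lithium enolate (LiN(SiMe3)2, THF, −78 °C) adds to 9 to give the hydroxy ester F7 as a stereoisomer mixture. Dess–Martin oxidation gives the configurationally labile β-keto ester F8. Transfer hydrogenation under Noyori conditions (RuCl(p-cymene)[(R,R)-TsDPEN], HCO2H–Et3N, CH2Cl2, 30 °C) should convert the rapidly racemising keto ester into the syn (2R,3S) hydroxy ester F9. The (R,R) catalyst is chosen by analogy with aryl ketone and α-alkoxy β-keto ester reductions. LiBH4 (THF, 0 °C) then gives 13.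

Step 10. The product enal may be homologated a second time to the dienal, or the electron-rich aldehyde may react sluggishly. The fallback sets out from 17 and returns at 19; it olefinates at the ester oxidation level and then adjusts the oxidation state. Ph3P=CHCO2Et (toluene–THF, 80 °C) gives the (E)-cinnamate ester F10. i-Bu2AlH (excess, CH2Cl2–THF, −78 °C) gives the allylic alcohol F11. MnO2 (acetone, rt) should oxidise only the allylic hydroxyl to give 19.

**Further compounds**

F1 | step 8 | 2-bromo-4-(1,3-dioxolan-2-yl)-6-methoxyphenol | COc1cc(cc(Br)c1O)C1OCCO1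
F2 | step 8 | (R)-4-benzyl-3-{[2-bromo-4-(1,3-dioxolan-2-yl)-6-methoxyphenoxy]acetyl}-1,3-oxazolidin-2-one | O=C(COc1c(Br)cc(cc1OC)C1OCCO1)N1[C@H](Cc2ccccc2)COC1=O
F3 | step 8 | (4R)-4-benzyl-3-{(2R,3S)-2-[2-bromo-4-(1,3-dioxolan-2-yl)-6-methoxyphenoxy]-3-hydroxy-3-[3-methoxy-4-(methoxymethoxy)phenyl]propanoyl}-1,3-oxazolidin-2-one | COCOc1ccc(cc1OC)[C@H](O)[C@@H](Oc1c(Br)cc(cc1OC)C1OCCO1)C(=O)N1[C@H](Cc2ccccc2)COC1=O
F4 | step 8 | (1S,2S)-2-[2-bromo-4-(1,3-dioxolan-2-yl)-6-methoxyphenoxy]-1-[3-methoxy-4-(methoxymethoxy)phenyl]propane-1,3-diol | COCOc1ccc(cc1OC)[C@H](O)[C@@H](Oc1c(Br)cc(cc1OC)C1OCCO1)CO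
F5 | step 8 | (1S,2S)-2-[2-bromo-4-(1,3-dioxolan-2-yl)-6-methoxyphenoxy]-1-[3-methoxy-4-(methoxymethoxy)phenyl]-3-(trityloxy)propan-1-ol | COCOc1ccc(cc1OC)[C@H](O)[C@@H](Oc1c(Br)cc(cc1OC)C1OCCO1)COC(c1ccccc1)(c1ccccc1)c1ccccc1
F6 | step 5 | ethyl [4-(1,3-dioxolan-2-yl)-2,6-diiodophenoxy]acetate | CCOC(=O)COc1c(I)cc(cc1I)C1OCCO1
F7 | step 5 | ethyl 2-[4-(1,3-dioxolan-2-yl)-2,6-diiodophenoxy]-3-hydroxy-3-[3-methoxy-4-(methoxymethoxy)phenyl]propanoate (mixture of stereoisomers) | CCOC(=O)C(Oc1c(I)cc(cc1I)C1OCCO1)C(O)c1ccc(OCOC)c(OC)c1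
F8 | step 5 | ethyl 2-[4-(1,3-dioxolan-2-yl)-2,6-diiodophenoxy]-3-[3-methoxy-4-(methoxymethoxy)phenyl]-3-oxopropanoate (racemic, configurationally labile) | CCOC(=O)C(Oc1c(I)cc(cc1I)C1OCCO1)C(=O)c1ccc(OCOC)c(OC)c1
F9 | step 5 | ethyl (2R,3S)-2-[4-(1,3-dioxolan-2-yl)-2,6-diiodophenoxy]-3-hydroxy-3-[3-methoxy-4-(methoxymethoxy)phenyl]propanoate | COCOc1ccc(cc1OC)[C@H](O)[C@@H](Oc1c(I)cc(cc1I)C1OCCO1)C(=O)OCC
F10 | step 10 | ethyl (E)-3-[(2S,3S)-3-(4-hydroxy-3-methoxyphenyl)-2-(hydroxymethyl)-8-methoxy-2,3-dihydro-1,4-benzodioxin-6-yl]prop-2-enoate | COc1cc([C@@H]2Oc3cc(/C=C/C(=O)OCC)cc(OC)c3O[C@H]2CO)ccc1O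
F11 | step 10 | (E)-3-[(2S,3S)-3-(4-hydroxy-3-methoxyphenyl)-2-(hydroxymethyl)-8-methoxy-2,3-dihydro-1,4-benzodioxin-6-yl]prop-2-en-1-ol | COc1cc([C@@H]2Oc3cc(/C=C/CO)cc(OC)c3O[C@H]2CO)ccc1O
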